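**Plan**

- Retrosynthesis: (i) the C8 ester, the C13 acetate and the silyl groups; (ii) the furanone O–C4 bond, cut together with a re-drawn C1–C6 bond, so that the ten-membered ring becomes the butenolide-fused decalin ketol 20 (ring A = C1–C6, ring B = C6–C10 + C1); (iii) ring A at C5–C6 and C1–C2 (Michael/aldol); (iv) ring B at C1–C6 (vinylogous Claisen); (v) the butenolide at C7=C11 (HWE); (vi) C8–C9 (Barbier).
- Forward order: γ-lactone → open-chain Weinreb amide → butenolide → ring B → ring A → one-step opening of the decalin to the ten-membered ring with closure of the furanone and formation of the 5(6)-ylidene lactone → acetate and side-chain ester.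
- Enabling feature: C1 and C6 are the two oxygen-bearing ring carbons (furanone O on C1, lactone O on C6) and lie 1,6 across the cyclodecane, and C4 is the allylic end of C4–C5=C6. An alkoxy radical on C1 of a C1–C6-bonded bicycle must therefore break C1–C6 to a lactone-stabilised C4–C5–C6 allyl system that sits under the new C1=O oxygen.
- Stereochemistry: C8 from (R)-glyceraldehyde acetonide (Felkin–Anh Barbier addition); C10 by cis-hydrogenation of the α-methylene lactone; the decalin centres C1, C4, C6 are made without control and erased; C4 is re-made in the key step under control of the C8–C10 bridge; the C5=C6 geometry is fixed by the ring; the side-chain Z geometry comes from a butenolide.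

Key step: step 13

Remark: the germacrane numbering of the target (ring C1–C10, lactone C11–C13, C14 on C10, C15 on C4) is used for all intermediates, and anti (Felkin–Anh) addition is assumed in step 1; if the addition were syn-selective, the (S)-aldehyde would be used instead.

**Route**

Step 1
Reactants: 1 (R)-2,2-dimethyl-1,3-dioxolane-4-carbaldehyde; 2 methyl 2-(bromomethyl)acrylate
Product: 4 (5S)-5-[(4R)-2,2-dimethyl-1,3-dioxolan-4-yl]-3-methylideneoxolan-2-one, via hydroxy ester 3 (not isolated)
Conditions: Zn, THF/sat. aq NH4Cl, 0 → 20 °C; then PPTS (cat.), toluene, 60 °C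
Reagents that add atoms: none
Why: Zinc Barbier 2-(alkoxycarbonyl)allylation of an α-alkoxy aldehyde followed by lactonisation is a standard entry to α-methylene-γ-butyrolactones, and Felkin–Anh (anti) attack directed by the dioxolane stereocentre should set C8.

Step 2
Reactants: 4 (5S)-5-[(4R)-2,2-dimethyl-1,3-dioxolan-4-yl]-3-methylideneoxolan-2-one
Product: 5 (3S,5S)-5-[(4R)-2,2-dimethyl-1,3-dioxolan-4-yl]-3-methyloxolan-2-one (cis)
Conditions: H2 (1 atm), Rh/Al2O3, EtOAc, 20 °C
Reagents that add atoms: none
Why: Heterogeneous hydrogenation of an α-methylene-γ-butyrolactone delivers hydrogen to the face opposite the C5 substituent and should give the cis-3,5-disubstituted lactone, which sets C10.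

Step 3
Reactants: 5 (3S,5S)-5-[(4R)-2,2-dimethyl-1,3-dioxolan-4-yl]-3-methyloxolan-2-one
Product: 7 (2S,4S)-4-(tert-butyldimethylsilyloxy)-4-[(4R)-2,2-dimethyl-1,3-dioxolan-4-yl]-N-methoxy-N,2-dimethylbutanamide, via hydroxy amide 6 (not isolated)
Conditions: MeNH(OMe)·HCl, Me3Al, CH2Cl2, 0 → 20 °C; Rochelle salt work-up; crude: TBSOTf, 2,6-lutidine, CH2Cl2, −78 → 0 °C
Reagents that add atoms: N,O-dimethylhydroxylamine hydrochloride (CNOC.Cl); tert-butyldimethylsilyl triflate (CC(C)(C)[Si](C)(C)OS(=O)(=O)C(F)(F)F)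
Why: Weinreb aminolysis of a lactone with the aluminium amide, with silylation of the γ-hydroxy amide before it can relactonise, is routine and touches neither stereocentre.

Step 4
Reactants: 7 (2S,4S)-4-(tert-butyldimethylsilyloxy)-4-[(4R)-2,2-dimethyl-1,3-dioxolan-4-yl]-N-methoxy-N,2-dimethylbutanamide
Product: 8 (2S,4S,5R)-4-(tert-butyldimethylsilyloxy)-5,6-dihydroxy-N-methoxy-N,2-dimethylhexanamide
Conditions: CuCl2·2H2O, MeCN, 0 °C
Reagents that add atoms: none
Why: A terminal isopropylidene acetal is hydrolysed by a mild Lewis acid much faster than a secondary TBS ether is lost.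

Step 5
Reactants: 9 benzyl 2-(diethoxyphosphoryl)acetate
Product: 11 benzyl 3-(tert-butyldimethylsilyloxy)-2-(diethoxyphosphoryl)propanoate (racemic), via hydroxymethyl phosphonate 10 (not isolated)
Conditions: (CH2O)n (1 eq), piperidine (cat.), THF, 60 °C; then TBSCl, imidazole, DMF, 20 °C
Reagents that add atoms: formaldehyde, used as paraformaldehyde (C=O); tert-butyldimethylsilyl chloride (CC(C)(C)[Si](C)(C)Cl)
Why: Base-catalysed hydroxymethylation (aldol addition to formaldehyde) of a phosphonoacetate should stop at the mono-adduct when formaldehyde is limiting, and the primary alcohol is then silylated in the usual way.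

Step 6
Reactants: 11 benzyl 3-(tert-butyldimethylsilyloxy)-2-(diethoxyphosphoryl)propanoate
Product: 12 3-(tert-butyldimethylsilyloxy)-2-(diethoxyphosphoryl)propanoic acid (racemic)
Conditions: H2 (1 atm), Pd/C, EtOAc, 20 °C
Reagents that add atoms: none
Why: Hydrogenolysis of the benzyl ester is neutral, so the β-silyloxy phosphonate has no base with which to eliminate.

Step 7
Reactants: 8 (2S,4S,5R)-4-(tert-butyldimethylsilyloxy)-5,6-dihydroxy-N-methoxy-N,2-dimethylhexanamide; 12 3-(tert-butyldimethylsilyloxy)-2-(diethoxyphosphoryl)propanoic acid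
Product: 13 (2R,3S,5S)-3-(tert-butyldimethylsilyloxy)-2-hydroxy-6-[methoxy(methyl)amino]-5-methyl-6-oxohexyl 3-(tert-butyldimethylsilyloxy)-2-(diethoxyphosphoryl)propanoate (mixture at the phosphonate carbon)
Conditions: DCC, DMAP (cat.), CH2Cl2, −20 → 0 °C
Reagents that add atoms: none
Why: Carbodiimide (Steglich) esterification at low temperature acylates the primary hydroxyl of a 1,2-diol in preference to the hindered secondary one.

Step 8
Reactants: 13 (2R,3S,5S)-hydroxy phosphonoacetate ester
Product: 14 (3S,5S)-3-(tert-butyldimethylsilyloxy)-6-[methoxy(methyl)amino]-5-methyl-2,6-dioxohexyl 3-(tert-butyldimethylsilyloxy)-2-(diethoxyphosphoryl)propanoate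
Conditions: Dess–Martin periodinane, NaHCO3, CH2Cl2, 0 → 20 °C
Reagents that add atoms: none
Why: Dess–Martin oxidation of a secondary alcohol under buffered, non-basic conditions leaves the α-silyloxy centre C8 and the phosphonoacetate untouched.

Step 9
Reactants: 14 (3S,5S)-keto phosphonoacetate ester
Product: 15 (2S,4S)-4-(tert-butyldimethylsilyloxy)-4-[4-(tert-butyldimethylsilyloxymethyl)-5-oxo-2,5-dihydrofuran-3-yl]-N-methoxy-N,2-dimethylbutanamide
Conditions: LiCl, DBU, MeCN, 0 °C
Reagents that add atoms: none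
Why: Intramolecular Horner–Wadsworth–Emmons olefination of an α-acyloxy ketone under Masamune–Roush conditions closes the butenolide, and the mild lithium chloride/amine base should limit β-elimination of the silyloxy group and epimerisation at C8.

Step 10
Reactants: 15 (2S,4S)-butenolide Weinreb amide
Product: 16 (4S,6S)-4-(tert-butyldimethylsilyloxy)-3-(tert-butyldimethylsilyloxymethyl)-6-methyl-5,6-dihydro-1-benzofuran-2,7(4H,7aH)-dione (C7a epimers in equilibrium with the 7-enol)
Conditions: LiHMDS (2.2 eq), THF, −78 → −20 °C; aq NH4Cl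
Reagents that add atoms: none
Why: Vinylogous Claisen (Dieckmann-type) cyclisation, in which the γ-CH2 of the butenolide is deprotonated to the 2-oxidofuran and acylated at its free γ-carbon (the α-carbon is blocked) by the Weinreb amide through a six-membered transition state, while the amide α-centre C10 is too weakly acidic to be touched.

Step 11
Reactants: 16 (4S,6S)-bicyclic keto butenolide; 17 3-methylbut-3-en-2-one
Product: 19 tricyclic ketol with ring A = C1(OH)–C2H2–C3(=O)–C4H(CH3)–C5H2–C6 fused at C1–C6 to ring B of 16 ((8S,10S), mixture at C1, C4, C6), via Michael adduct 18 (not isolated)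
Conditions: 17 (1.5 eq), Et3N (0.2 eq), CH2Cl2, 20 °C; then pyrrolidine, AcOH (0.3 eq each), 20 °C
Reagents that add atoms: none
Why: Robinson-type annulation stopped at the ketol (as for the Hajos–Parrish ketol), in which the doubly activated C6–H adds to the enone and the enamine of the methyl ketone closes onto the C1 ketone (6-enolexo aldol); the isomer mixture at C1, C4 and C6 does not matter because all three centres are made planar later.

Step 12
Reactants: 19 tricyclic ketol
Product: 20 tricyclic enone ketol with ring A = C1(OH)–C2H2–C3(=O)–C4(CH3)=C5H–C6 ((8S,10S), mixture at C1, C6)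
Conditions: IBX, DMSO–fluorobenzene, 70 °C
Reagents that add atoms: none
Why: IBX dehydrogenation of a ketone to its enone can only go toward C4–C5 because C1 carries no hydrogen, and it removes the C4 stereocentre.

Step 13
Reactants: 20 tricyclic enone ketol
Product: 23 (4S,8S,10S)-8-O,13-O-bis(tert-butyldimethylsilyl)-1,4-epoxy-8,13-dihydroxy-3-oxogermacra-1,5E,7(11)-trien-12,6-olide, via hypoiodite 21 (not isolated), via allylic iodide 22 (not isolated)
Conditions: PhI(OAc)2 (1.5 eq), I2 (1.0 eq), CH2Cl2, visible light, 20 °C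
Reagents that add atoms: none
Why: Proposed new method: the C1 hypoiodite 21 is homolysed by light to the C1 alkoxy radical, which cleaves the C1–C6 ring-fusion bond because only this β-scission gives a tertiary, lactone-oxygen-substituted radical conjugated with C7=C11 and, after rotation, with C4=C5; iodine transfer and ionisation (via 22) give the C4–C5–C6 allyl cation, the oxygen of the C1 ketone just formed adds to C4, and loss of H-2 gives the 3(2H)-furanone. The closest known reaction type is the Suárez hypoiodite β-fragmentation with radical–polar crossover and oxygen capture of the resulting oxocarbenium ion, as used for ring expansion of bicyclic carbinols to medium-ring ketones; capture of the vinylogous cation at C4 by a carbonyl oxygen is the untested part. The furanone (O, C1, C2, C3, C4) closes 5-exo at the C4 end of the allyl cation, the ten-membered carbocycle arises by cleavage and not by closure, and C5=C6 must form with C4 and C7 cis because both stay in the ring. C4 is the only new stereocentre and should be set under substrate control, the C1 oxygen being held by the C8–C10 bridge over the face of the planar C3–C4–C5–C6 unit that leaves both methyl groups and the C8 silyloxy group outside; the C1/C6 isomers of 20 converge because both centres become planar. The step needs scission of C1–C6 and not of C1–C2 or C1–C10, which the captodative C6 radical secures, and closure of the C1 oxygen on C4 and not of the C3 oxygen on C6 or of C2 on C6. The latter is expected because C2 is not yet enolised when the cation forms, and because the C3-oxygen adduct is an ionisable spiroketal that can revert, whereas deprotonation of the C1-oxygen adduct is irreversible.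

Step 14
Reactants: 23 bis-silyl ether of the tricyclic core
Product: 24 (4S,8S,10S)-1,4-epoxy-8,13-dihydroxy-3-oxogermacra-1,5E,7(11)-trien-12,6-olide
Conditions: HF·pyridine, pyridine, THF, 0 → 20 °C
Reagents that add atoms: none
Why: Buffered HF·pyridine removes both silyl ethers without the base to which the allylic C13 oxygen and the ylidene butenolide are sensitive.

Step 15
Reactants: 24 (4S,8S,10S)-8,13-diol
Product: 25 (4S,8S,10S)-13-acetoxy-1,4-epoxy-8-hydroxy-3-oxogermacra-1,5E,7(11)-trien-12,6-olide
Conditions: AcCl (1.05 eq), 2,4,6-collidine, CH2Cl2, −78 °C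
Reagents that add atoms: acetyl chloride (CC(Cl)=O)
Why: Kinetic acylation at low temperature distinguishes the primary allylic C13 hydroxyl from the hindered secondary C8 hydroxyl.

Step 16
Reactants: 26 4-methylfuran-2(5H)-one
Product: 29 (Z)-4-(tert-butyldimethylsilyloxy)-3-methylbut-2-enoic acid, via potassium hydroxy carboxylate 27 (not isolated), via bis-silyl compound 28 (not isolated)
Conditions: KOH (1 eq), MeOH/H2O, 20 °C; evaporate; TBSCl (2.2 eq), imidazole, DMF; then K2CO3, MeOH/THF/H2O; citric acid to pH 4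
Reagents that add atoms: potassium hydroxide ([K+].[OH-]); tert-butyldimethylsilyl chloride (CC(C)(C)[Si](C)(C)Cl)
Why: Saponification of the butenolide gives the γ-hydroxy carboxylate with the ring (Z) geometry retained, and exhaustive silylation followed by selective cleavage of the silyl ester is the standard route to the O-silyl hydroxy acid.

Step 17
Reactants: 25 (4S,8S,10S)-13-acetoxy-8-hydroxy core; 29 (Z)-4-(tert-butyldimethylsilyloxy)-3-methylbut-2-enoic acid
Product: 31 O-TBS ether of the target at the side-chain hydroxyl, via mixed anhydride 30 (not isolated)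
Conditions: 29, 2,4,6-trichlorobenzoyl chloride, Et3N, THF, 20 °C; then 25, DMAP, toluene, 20 °C
Reagents that add atoms: none
Why: Yamaguchi esterification acylates hindered secondary alcohols under mild conditions through the mixed anhydride and leaves the C13 acetate alone.

Step 18
Reactants: 31 O-TBS ether of the target
Product: 32 (4S,8S,10S)-13-acetoxy-1,4-epoxy-3-oxogermacra-1,5E,7(11)-trien-12,6-olid-8-yl (Z)-4-hydroxy-3-methylbut-2-enoate (CNP0269057.1)
Conditions: HF·pyridine, pyridine, THF, 0 °C
Reagents that add atoms: none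
Why: Buffered fluoride desilylation at 0 °C frees the primary alcohol without supplying the base that would let the (Z)-γ-hydroxy enoate lactonise and release the C8 alcohol.

**Compound list**

1 | (R)-2,2-dimethyl-1,3-dioxolane-4-carbaldehyde | O=C[C@H]1COC(C)(C)O1 | starting material
2 | methyl 2-(bromomethyl)acrylate | COC(=O)C(=C)CBr | starting material
3 | methyl (4S)-4-[(4R)-2,2-dimethyl-1,3-dioxolan-4-yl]-4-hydroxy-2-methylidenebutanoate | COC(=O)C(=C)C[C@H](O)[C@H]1COC(C)(C)O1 | intermediate
4 | (5S)-5-[(4R)-2,2-dimethyl-1,3-dioxolan-4-yl]-3-methylideneoxolan-2-one | C=C1C[C@H](OC1=O)[C@H]2COC(C)(C)O2 | intermediate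
5 | (3S,5S)-5-[(4R)-2,2-dimethyl-1,3-dioxolan-4-yl]-3-methyloxolan-2-one | C[C@H]1C[C@H](OC1=O)[C@H]2COC(C)(C)O2 | intermediate
6 | (2S,4S)-4-[(4R)-2,2-dimethyl-1,3-dioxolan-4-yl]-4-hydroxy-N-methoxy-N,2-dimethylbutanamide | CON(C)C(=O)[C@@H](C)C[C@H](O)[C@H]1COC(C)(C)O1 | intermediate
7 | (2S,4S)-4-(tert-butyldimethylsilyloxy)-4-[(4R)-2,2-dimethyl-1,3-dioxolan-4-yl]-N-methoxy-N,2-dimethylbutanamide | CON(C)C(=O)[C@@H](C)C[C@H](O[Si](C)(C)C(C)(C)C)[C@H]1COC(C)(C)O1 | intermediate
8 | (2S,4S,5R)-4-(tert-butyldimethylsilyloxy)-5,6-dihydroxy-N-methoxy-N,2-dimethylhexanamide | CON(C)C(=O)[C@@H](C)C[C@H](O[Si](C)(C)C(C)(C)C)[C@H](O)CO | intermediate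
9 | benzyl 2-(diethoxyphosphoryl)acetate | CCOP(=O)(OCC)CC(=O)OCc1ccccc1 | starting material
10 | benzyl 2-(diethoxyphosphoryl)-3-hydroxypropanoate (racemic) | CCOP(=O)(OCC)C(CO)C(=O)OCc1ccccc1 | intermediate
11 | benzyl 3-(tert-butyldimethylsilyloxy)-2-(diethoxyphosphoryl)propanoate (racemic) | CCOP(=O)(OCC)C(CO[Si](C)(C)C(C)(C)C)C(=O)OCc1ccccc1 | intermediate
12 | 3-(tert-butyldimethylsilyloxy)-2-(diethoxyphosphoryl)propanoic acid (racemic) | CCOP(=O)(OCC)C(CO[Si](C)(C)C(C)(C)C)C(=O)O | intermediate
13 | (2R,3S,5S)-3-(tert-butyldimethylsilyloxy)-2-hydroxy-6-[methoxy(methyl)amino]-5-methyl-6-oxohexyl 3-(tert-butyldimethylsilyloxy)-2-(diethoxyphosphoryl)propanoate | CON(C)C(=O)[C@@H](C)C[C@H](O[Si](C)(C)C(C)(C)C)[C@H](O)COC(=O)C(CO[Si](C)(C)C(C)(C)C)P(=O)(OCC)OCC | intermediate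
14 | (3S,5S)-3-(tert-butyldimethylsilyloxy)-6-[methoxy(methyl)amino]-5-methyl-2,6-dioxohexyl 3-(tert-butyldimethylsilyloxy)-2-(diethoxyphosphoryl)propanoate | CON(C)C(=O)[C@@H](C)C[C@H](O[Si](C)(C)C(C)(C)C)C(=O)COC(=O)C(CO[Si](C)(C)C(C)(C)C)P(=O)(OCC)OCC | intermediate
15 | (2S,4S)-4-(tert-butyldimethylsilyloxy)-4-[4-(tert-butyldimethylsilyloxymethyl)-5-oxo-2,5-dihydrofuran-3-yl]-N-methoxy-N,2-dimethylbutanamide | CON(C)C(=O)[C@@H](C)C[C@H](O[Si](C)(C)C(C)(C)C)C1=C(CO[Si](C)(C)C(C)(C)C)C(=O)OC1 | intermediate
16 | (4S,6S)-4-(tert-butyldimethylsilyloxy)-3-(tert-butyldimethylsilyloxymethyl)-6-methyl-5,6-dihydro-1-benzofuran-2,7(4H,7aH)-dione | CC(C)(C)[Si](C)(C)OCC1=C2[C@@H](O[Si](C)(C)C(C)(C)C)C[C@H](C)C(=O)C2OC1=O | intermediate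
17 | 3-methylbut-3-en-2-one | CC(=O)C(C)=C | starting material
18 | Michael adduct: 16 carrying a 2-methyl-3-oxobutyl group on C6 (C7a of the benzofuranone), mixture at C4 and C6 | CC(C)(C)[Si](C)(C)OCC1=C2[C@@H](O[Si](C)(C)C(C)(C)C)C[C@H](C)C(=O)C2(CC(C)C(C)=O)OC1=O | intermediate
19 | tricyclic ketol (ring A: C1 carbinol, C3 ketone, C4 methyl; (8S,10S), mixture at C1, C4, C6) | CC(C)(C)[Si](C)(C)OCC1=C2[C@@H](O[Si](C)(C)C(C)(C)C)C[C@H](C)C3(O)CC(=O)C(C)CC23OC1=O | intermediate
20 | tricyclic enone ketol (ring A: C1 carbinol, C3 ketone, C4=C5; (8S,10S), mixture at C1, C6) | CC(C)(C)[Si](C)(C)OCC1=C2[C@@H](O[Si](C)(C)C(C)(C)C)C[C@H](C)C3(O)CC(=O)C(C)=CC23OC1=O | intermediate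
21 | C1 hypoiodite of 20 | CC(C)(C)[Si](C)(C)OCC1=C2[C@@H](O[Si](C)(C)C(C)(C)C)C[C@H](C)C3(OI)CC(=O)C(C)=CC23OC1=O | intermediate
22 | ring-expanded allylic iodide (ten-membered 1,3-diketone, Z-C4=C5, iodine on C6 of the butenolide) | CC(C)(C)[Si](C)(C)OCC1=C2[C@@H](O[Si](C)(C)C(C)(C)C)C[C@H](C)C(=O)CC(=O)/C(C)=C\C2(I)OC1=O | intermediate
23 | (4S,8S,10S)-8,13-bis(tert-butyldimethylsilyloxy)-1,4-epoxy-3-oxogermacra-1,5E,7(11)-trien-12,6-olide | CC(C)(C)[Si](C)(C)OCC1=C2/C(=C\[C@]3(C)OC(=CC3=O)[C@@H](C)C[C@@H]2O[Si](C)(C)C(C)(C)C)OC1=O | intermediate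
24 | (4S,8S,10S)-1,4-epoxy-8,13-dihydroxy-3-oxogermacra-1,5E,7(11)-trien-12,6-olide | OCC1=C2/C(=C\[C@]3(C)OC(=CC3=O)[C@@H](C)C[C@@H]2O)OC1=O | intermediate
25 | (4S,8S,10S)-13-acetoxy-1,4-epoxy-8-hydroxy-3-oxogermacra-1,5E,7(11)-trien-12,6-olide | CC(=O)OCC1=C2/C(=C\[C@]3(C)OC(=CC3=O)[C@@H](C)C[C@@H]2O)OC1=O | intermediate
26 | 4-methylfuran-2(5H)-one | CC1=CC(=O)OC1 | starting material
27 | potassium (Z)-4-hydroxy-3-methylbut-2-enoate | [K+].[O-]C(=O)/C=C(/C)CO | intermediate
28 | tert-butyldimethylsilyl (Z)-4-(tert-butyldimethylsilyloxy)-3-methylbut-2-enoate | CC(C)(C)[Si](C)(C)OC(=O)/C=C(/C)CO[Si](C)(C)C(C)(C)C | intermediate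
29 | (Z)-4-(tert-butyldimethylsilyloxy)-3-methylbut-2-enoic acid | OC(=O)/C=C(/C)CO[Si](C)(C)C(C)(C)C | intermediate
30 | mixed anhydride of 29 with 2,4,6-trichlorobenzoic acid | O=C(OC(=O)c1c(Cl)cc(Cl)cc1Cl)/C=C(/C)CO[Si](C)(C)C(C)(C)C | intermediate
31 | (4S,8S,10S)-13-acetoxy-1,4-epoxy-3-oxogermacra-1,5E,7(11)-trien-12,6-olid-8-yl (Z)-4-(tert-butyldimethylsilyloxy)-3-methylbut-2-enoate | CC(=O)OCC1=C2/C(=C\[C@]3(C)OC(=CC3=O)[C@@H](C)C[C@@H]2OC(=O)/C=C(/C)CO[Si](C)(C)C(C)(C)C)OC1=O | intermediate
32 | (4S,8S,10S)-13-acetoxy-1,4-epoxy-3-oxogermacra-1,5E,7(11)-trien-12,6-olid-8-yl (Z)-4-hydroxy-3-methylbut-2-enoate (CNP0269057.1) | CC(=O)OCC1=C2/C(=C\[C@]3(C)OC(=CC3=O)[C@@H](C)C[C@@H]2OC(=O)/C=C(/C)CO)OC1=O | target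

**Step count and risks**

Total step count: 18 (steps 5, 6 and 16 prepare the two acid partners). Longest linear sequence: 15 steps (1–4, 7–15, 17, 18, from compound 1).

Steps most likely to fail:

1. Step 13 (proposed new method). The allyl cation may be intercepted before the C1 carbonyl oxygen reaches C4, either by the C3 carbonyl oxygen at C6 (spiroketal formation) or by acetate or iodide, and the C1 oxygen may close on the wrong face of C4 (poor facial selectivity). The fallback uses known reactions and sets out from 20. The hypoiodite fragmentation is run as above and the crude product is hydrolysed with aqueous NaHCO3, so that the cation is captured by water at C6; this is the usual outcome of the fragmentation when the radical is α-oxygenated and should give the ring-expanded γ-hydroxybutenolide F1 (ten-membered ring, C1 ketone, Z-enone C3(=O)–C4=C5, C6 hemiketal). F1 is in ring–chain equilibrium with the C6 keto acid, whose C3(=O)–C4=C5–C6(=O) enedione should accept the C1 enol oxygen at C4 in a transannular 5-exo oxa-Michael addition (Et3N, CH2Cl2, 20 °C). That addition is reversible, so C4 is set under thermodynamic control, and it should give the furanone hemiketal F2. Acid-catalysed dehydration of the γ-hydroxybutenolide (CSA, toluene, 60 °C) then forms the C5=C6 ylidene lactone and the route is rejoined at 23.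

2. Step 10. The lithium oxidofuran may be acylated at its α-carbon instead of the γ-carbon, may lose silanolate from C13 (elimination to an α-methylene lactone), or may simply be quenched without closing the six-membered ring. The fallback sets out from 15 and replaces the Claisen acylation by an aldol closure. The Weinreb amide is reduced with Cp2Zr(H)Cl (THF, 20 °C), which spares the lactone, to the aldehyde F3. A DBU-catalysed intramolecular direct vinylogous aldol addition (CH2Cl2, 0 °C), γ-selective for butenolides, should close ring B to the C1 carbinol F4, and Dess–Martin oxidation of F4 returns to the route at 16.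

3. Step 12. In hot DMSO the β-hydroxy ketone may dehydrate to the cross-conjugated dienone or undergo retro-aldol opening of ring A before or after dehydrogenation. The fallback sets out from 19. TMSOTf and Et3N (CH2Cl2, 0 °C) should give the bis-silyl compound F5, in which the tertiary C1 hydroxyl is capped and the ketone is held as the more substituted (thermodynamic) C3=C4 silyl enol ether. Saegusa–Ito oxidation with Pd(OAc)2 in MeCN then gives the enone silyl ether F6, and K2CO3 in MeOH removes the C1 trimethylsilyl group to rejoin the route at 20.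

Further compounds
F1 | step 13 | ring-expanded γ-hydroxybutenolide (ten-membered 1,3-diketone, Z-C4=C5, hydroxyl on C6; (8S,10S)) | CC(C)(C)[Si](C)(C)OCC1=C2[C@@H](O[Si](C)(C)C(C)(C)C)C[C@H](C)C(=O)CC(=O)/C(C)=C\C2(O)OC1=O
F2 | step 13 | furanone hemiketal (1,4-epoxy-3-oxo-1-ene closed, C5H2, hydroxyl on C6; (4S,8S,10S)) | CC(C)(C)[Si](C)(C)OCC1=C2[C@@H](O[Si](C)(C)C(C)(C)C)C[C@H](C)C3=CC(=O)[C@@](C)(O3)CC2(O)OC1=O
F3 | step 10 | (2S,4S)-4-(tert-butyldimethylsilyloxy)-4-[4-(tert-butyldimethylsilyloxymethyl)-5-oxo-2,5-dihydrofuran-3-yl]-2-methylbutanal | O=C[C@@H](C)C[C@H](O[Si](C)(C)C(C)(C)C)C1=C(CO[Si](C)(C)C(C)(C)C)C(=O)OC1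
F4 | step 10 | (4S,6S)-4-(tert-butyldimethylsilyloxy)-3-(tert-butyldimethylsilyloxymethyl)-7-hydroxy-6-methyl-5,6,7,7a-tetrahydro-1-benzofuran-2(4H)-one | CC(C)(C)[Si](C)(C)OCC1=C2[C@@H](O[Si](C)(C)C(C)(C)C)C[C@H](C)C(O)C2OC1=O
F5 | step 12 | bis(trimethylsilyl) derivative of 19 (C1–OTMS, C3=C4 trimethylsilyl enol ether) | CC(C)(C)[Si](C)(C)OCC1=C2[C@@H](O[Si](C)(C)C(C)(C)C)C[C@H](C)C3(O[Si](C)(C)C)CC(O[Si](C)(C)C)=C(C)CC23OC1=O
F6 | step 12 | C1 trimethylsilyl ether of 20 | CC(C)(C)[Si](C)(C)OCC1=C2[C@@H](O[Si](C)(C)C(C)(C)C)C[C@H](C)C3(O[Si](C)(C)C)CC(=O)C(C)=CC23OC1=O
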